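## Structural features

The target is a benzoic acid whose only ring (C1–C6) carries the carboxyl group at C1, an unbranched thirteen-carbon chain at C2 and free phenols at C4 and C6, so it is a 6-alkyl-β-resorcylic acid built on a 1,2,3,5-tetrasubstituted benzene. The chain is joined to the ring through its C1' methylene and bears acetoxy groups at C2' and C12', both of S configuration. The two stereocentres are separated by nine methylenes, so neither can direct the other, each must be set independently, and an epimer at one centre will not be separable once both are present. Fragile points are the two secondary acetates (lost to alkoxide or hydroxide), the electron-rich resorcinol (oxidation, electrophilic attack) and the salicylic-type acid (decarboxylation on heating or in acid). The C2' oxygen stands δ to the carboxyl carbon, so a free C2' hydroxyl beside any activated carboxyl closes a six-membered lactone (a 3,4-dihydroisocoumarin), and the target is in effect the ring-opened, O-acetylated form of that lactone. The real difficulty is therefore the end-state differentiation (two carbinols acetylated, two phenols and the acid free, the C2' hydroxyl never liberated late) together with the regiospecific placement of three different substituents on neighbouring ring carbons. The key step exploits the fact that C1 and C6 are the central carbon and one carbonyl carbon of a malonate, while C2 to C5 are the four carbons of a but-3-en-2-one that carries the chain on its β-carbon. The 2,4-dihydroxybenzoate is thus the dehydrogenated form of a 2,4-dioxocyclohexanecarboxylate, and carboxyl, both oxygens and the chain are positioned by connectivity alone.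

## Logic of the disconnections

17 from 16: the last bond cut is the O–CH2Ph bond of a benzyl ester. The free acid is the group most likely to decarboxylate or to take part in lactone formation, so it should appear only in a final, neutral operation. The gain is that the carboxyl travels as an ester through every ionic step. The demand is that the benzyl ester is the only hydrogenolysable group in 16 and that the same ester type is already used when the ring is built.

16 from 15 from 14: the four O–acetyl bonds are cut, the two aliphatic ones being traced to silyl ethers in 14 and the two phenolic ones being an accepted by-product in 15. Acetates cannot survive the alkoxide of the ring construction, so the carbinol oxygens must arrive as base-stable ethers and be turned into acetates without passing through a free C2' hydroxyl. One oxygen protecting group then serves from chain assembly to the arene stage. The forward steps must act at oxygen only (retention at C2' and C12') and must discriminate aryl from alkyl acetates cleanly.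

14 from 13: no skeletal bond is cut; two hydrogens are returned to the ring, converting the arene into a 2,4-dioxocyclohexanecarboxylate. That oxidation level is the direct outcome of a condensation, so the arene regiochemistry problem becomes an acyclic connectivity problem and the two ring stereocentres of 13 are of no consequence. The forward step needs an oxidant that removes exactly one equivalent of hydrogen and spares silyl ethers, benzyl ester and the resorcinol it creates.

13 from 10 and 11, through 12: ring bonds C1–C2 and C5–C6 are cut. C1 and C6 fall to 11, and C2–C5 with the whole side chain fall to 10, which carries both stereocentres and no ring. This is the largest simplification in the plan and requires no aryl organometallic. The demand is that conjugate addition to 10 outruns γ-deprotonation, and that the second C–C bond forms from the methyl-side enolate.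

10 from 8 and 9: the C3=C4 double bond of 10 is cut by a metathesis transform. This is preferred to an aldehyde olefination because it avoids a β-silyloxy aldehyde, which is prone to eliminate, and is one step shorter. The acetonylidene unit comes in one step from 9. The forward step must be E-selective and must suppress homodimerisation of 8.

8 from 7 from 6: the two Si–O bonds are cut first, then the bond between the vinyl group and the adjacent CH2 of 7, which reveals a terminal epoxide. Opening occurs at the unsubstituted carbon, so the configuration of C2' is that of the oxirane carbon of 6. Silylation is postponed until both hydroxyls exist, so one operation suffices. The demand is strict regioselectivity for the CH2 terminus and one extra equivalent of organometallic for the free hydroxyl.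

6 from 5 from 4: the oxirane C–O bonds are removed to the terminal alkene, and the C2' configuration is obtained by resolving the epimeric pair 5. The distant C12' centre cannot direct the epoxidation, so reagent control is required; a kinetic resolution is chosen because it can deliver the highest stereochemical purity, which matters since C2' epimers are inseparable later. The gain is that the alkene already present in 1 becomes the second stereocentre. The price is loss of half the material, taken at the earliest and cheapest point.

4 from 1 and 2, through 3: the C3–C4 bond of 4 is cut. The C12' configuration comes unchanged from the chiral pool in 2, and 1 supplies nine methylenes and the terminal alkene. The forward step must open 2 only at its CH2.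

## Other disconnections considered

Alternative 1: The cut is made at the bond from ring C2 to C1' and at the bond from ring C1 to the carboxyl carbon, and the ring is taken from a preformed dimethoxyarene. In the forward sense the chlorohydrin (2S,12S)-12-(tert-butyldimethylsilyloxy)-1-chlorotridecan-2-ol A2 would be deprotonated at oxygen and reductively lithiated at carbon. The dianion from A2 then adds to the aryne 3,5-dimethoxybenzyne A3 at the aryne carbon remote from the flanking methoxy group, so the new aryllithium sits ortho to that methoxy group. Capture of carbon dioxide and acidic work-up would give the lactone (3S)-3-[(10S)-10-(tert-butyldimethylsilyloxy)undecyl]-6,8-dimethoxyisochroman-1-one A1.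
- In its favour: it is highly convergent, joins three components in one flask, takes C2' from the chiral pool without any resolution and needs no dehydrogenation. On convergence and on the source of C2' it is the better plan.
- Against it: A1 holds the C2' oxygen in exactly the lactone that the target must not be. The endgame would have to open a thermodynamically favoured δ-lactone and acetylate the liberated hydroxyl faster than it recloses. It would also have to cleave two aryl methyl ethers with boron or aluminium halides that acetates do not tolerate, which forces a further round of phenol/carbinol differentiation. The strongly basic, cryogenic chemistry must keep the dianion from A2 from fragmenting to a terminal alkene and must keep the precursor of A3 from being consumed by the alkyllithium acting as a base.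
- Comparison: on structure both plans fix the ring substitution unambiguously, one by aryne polarisation and one by connectivity, and here the alternative is the equal of the chosen plan. On mechanism the alternative is kinetically controlled carbanion chemistry, whereas the chosen annulation is driven to a stabilised enolate. On step economy the alternative is shorter up to the ring-bearing intermediate, but is expected to lose that advantage in an endgame that runs against the lactone's stability. The chosen plan never forms the lactone.

Alternative 2: The cut is made at the two carbinol C–O bonds, which are traced to C–C(=O)CH3 bonds. In the forward sense the diketone (3S,13S)-3-{[3,5-bis(benzyloxy)phenyl]methyl}-13-methylpentadecane-2,14-dione A5 would be treated with a peracid. Each secondary carbon migrates in preference to methyl and with retention, giving (2S,12S)-1-[3,5-bis(benzyloxy)phenyl]tridecane-2,12-diyl diacetate A4; no ring closes.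
- In its favour: the acetates are made directly as acetates, so the chain oxygens never need a protecting group and no hydroxyl ever sits next to a carboxyl derivative; on that point it is better than the chosen plan. The stereocentres would be set as carbon centres by auxiliary-controlled enolate alkylation, whose diastereomeric intermediates can be purified; that is also an advantage over a route in which remote epimers cannot be separated.
- Against it: A4 still lacks the ring carboxyl, which must then be introduced between the chain and one oxygen by formylation and oxidation, in competition with the position between the two oxygens. The α-stereocentres of A5 are enolisable and can erode under the acidic oxidation. The electron-rich bis(benzyloxy)arene is itself a peracid substrate, and hindered dialkyl ketones need the strongest peracids. Two auxiliary alkylations, two methyl ketone syntheses, the oxidation, carboxylation and debenzylation add up to a longer sequence.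
- Comparison: on structure the alternative solves the acetate problem best and the arene problem worst, the chosen plan the reverse. On mechanism both rely on well-understood, stereospecific oxygen-centred events for the carbinols, and are equal there. On step economy the chosen plan is clearly shorter.

Alternative 3: The cut is made at ring bonds C2–C3 and C1–C6, so that C1 and C2 come from an alkyne and C3–C6 from a diene. In the forward sense the ynoate benzyl (5S,15S)-5,15-bis(acetyloxy)hexadec-2-ynoate A7 and the diene 5,5-dimethyl-1,3-bis(trimethylsilyloxy)cyclohexa-1,3-diene A8 would undergo a thermal [4+2] cycloaddition. The bridged adduct then expels its gem-dimethyl-substituted two-carbon bridge as a volatile alkene (Alder–Rickert fragmentation), and desilylation on work-up would give benzyl 2-[(2S,12S)-2,12-diacetoxytridecyl]-4,6-dihydroxybenzoate A6. The ester A6 is the same compound as 16.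
- In its favour: the arene is formed at the correct oxidation level under neutral conditions with the acetates already in place. Silyl-to-acetyl exchange, phenolic acetate removal and dehydrogenation all disappear and only hydrogenolysis remains. On step economy and on the endgame it is the better plan, and its stereochemical groundwork (an alkynoate from the same kind of resolved epoxide as 6) is equal.
- Against it: A7 is an internal, β-alkyl ynoate and therefore a sluggish dienophile. The nucleophilic terminus of A8, which must bond to the chain-bearing alkyne carbon, is next to the quaternary gem-dimethyl carbon. Forcing temperatures are then likely, at which the homopropargylic acetate can eliminate, the ynoate can isomerise to an allenoate and the silyl enol ethers can degrade. Weaker polarisation than in a terminal propiolate also puts the regiochemistry in doubt.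
- Comparison: on structure both plans place the substituents by connectivity. On mechanism the alternative stakes everything on one pericyclic step with little room for rescue, whereas the chosen annulation is ionic, stepwise and thermodynamically driven. The chosen plan accepts about three more steps for that security.

Key step: step 7

Remark on the chemistry: ring atoms of 12 and 13 are numbered as in the target arene (C1 carboxyl-bearing, C2 chain-bearing, C4 and C6 oxygen-bearing). The ring stereocentres of 12 and 13 form as mixtures and are written without configuration, and 13 is drawn as the diketo tautomer although it should exist largely as an enol.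

## Route

Step 1
Reactants: 1 10-bromodec-1-ene; 2 (S)-propylene oxide [(2S)-2-methyloxirane]
Product: 4 (2S)-tridec-12-en-2-ol, via dec-9-enylmagnesium bromide 3 (not isolated)
Conditions: Mg (1.2 equiv), THF, 45 °C; then CuI (10 mol%), 2 (1.2 equiv), THF, −30 → 0 °C; aq. NH4Cl
Reagents that add atoms: none
Why: Copper-catalysed Grignard opening of a monosubstituted epoxide by SN2 attack at the unsubstituted carbon; the stereocentre of 2 is not involved, so the (S)-carbinol that becomes C12' is carried over unchanged.

Step 2
Reactants: 4 (2S)-tridec-12-en-2-ol
Product: 5 (2S)-11-(oxiran-2-yl)undecan-2-ol (both epimers at the oxirane carbon)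
Conditions: mCPBA (1.2 equiv), NaHCO3, CH2Cl2, 0 °C → rt
Reagents that add atoms: mCPBA, OOC(=O)c1cccc(Cl)c1
Why: Prilezhaev epoxidation of the isolated terminal alkene; the remote carbinol gives no facial bias, so both epimers are expected and are sorted in step 3, and the bicarbonate buffer protects the epoxide from the acid by-product.

Step 3
Reactants: 5 (2S)-11-(oxiran-2-yl)undecan-2-ol (epimer pair)
Product: 6 (2S)-11-[(2S)-oxiran-2-yl]undecan-2-ol
Conditions: (S,S)-(salen)Co(OAc) (0.5 mol%; trivalent cobalt, salen = N,N'-bis(3,5-di-tert-butylsalicylidene)cyclohexane-1,2-diaminate), H2O (0.55 equiv), THF, 0 °C → rt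
Reagents that add atoms: none
Why: Hydrolytic kinetic resolution of a terminal epoxide: the (S,S) catalyst should activate only the (R)-oxirane epimer towards water, which is hydrolysed to a polar triol removed by chromatography, leaving the (S)-oxirane that becomes C2'; a slight excess of water over half an equivalent should consume the unwanted epimer completely, and a remote secondary alcohol does not compete with water.

Step 4
Reactants: 6 (2S)-11-[(2S)-oxiran-2-yl]undecan-2-ol
Product: 7 (4S,14S)-pentadec-1-ene-4,14-diol
Conditions: CH2=CHMgBr (3 equiv), CuI (15 mol%), THF, −40 → 0 °C; aq. NH4Cl
Reagents that add atoms: vinylmagnesium bromide, C=C[Mg]Br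
Why: Copper-catalysed SN2 opening of the terminal epoxide at its CH2 terminus by the vinyl Grignard reagent; the first equivalent is consumed by the free hydroxyl, and the oxirane stereocentre is not attacked, so its configuration is retained.

Step 5
Reactants: 7 (4S,14S)-pentadec-1-ene-4,14-diol
Product: 8 (4S,14S)-4,14-bis(tert-butyldimethylsilyloxy)pentadec-1-ene
Conditions: TBSCl (2.5 equiv), imidazole (5 equiv), DMF, rt
Reagents that add atoms: tert-butyldimethylsilyl chloride, CC(C)(C)[Si](C)(C)Cl
Why: Standard imidazole-promoted silylation of both secondary alcohols in one operation; TBS ethers are chosen because they withstand alkoxide, ruthenium carbenes and DDQ and can later be exchanged for acetyl without freeing the alcohol.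

Step 6
Reactants: 8 (4S,14S)-4,14-bis(tert-butyldimethylsilyloxy)pentadec-1-ene; 9 but-3-en-2-one (methyl vinyl ketone)
Product: 10 (3E,6S,16S)-6,16-bis(tert-butyldimethylsilyloxy)heptadec-3-en-2-one
Conditions: 9 (4 equiv), second-generation Hoveyda–Grubbs catalyst (C31H38Cl2N2ORu, 3 mol%), CH2Cl2, 40 °C
Reagents that add atoms: none
Why: Olefin cross-metathesis of a terminal alkene (type 1) with an electron-poor vinyl ketone (type 2); the excess of 9 suppresses homodimerisation of 8, the enone forms with thermodynamic E-selectivity, and ethene leaves the mixture.

Step 7
Reactants: 10 (3E,6S,16S)-6,16-bis(tert-butyldimethylsilyloxy)heptadec-3-en-2-one; 11 dibenzyl malonate (dibenzyl propanedioate)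
Product: 13 benzyl 6-[(2S,12S)-2,12-bis(tert-butyldimethylsilyloxy)tridecyl]-2,4-dioxocyclohexane-1-carboxylate (ring centres unassigned), via Michael adduct 12 (not isolated)
Conditions: 11 (1.1 equiv), NaOCH2Ph (1.0 M in PhCH2OH, 0.1 equiv), THF, 0 °C → rt; then NaOCH2Ph (1.1 equiv), 60 °C; AcOH (1.5 equiv), 0 °C
Reagents that add atoms: none
Why: Catalytic benzyloxide deprotonates 11 and the soft malonate anion adds to the β-carbon of the E-enone 10 (chain C4, which becomes ring C2) in a Michael addition that forms ring bond C1–C2; proton transfer leaves 12 as its malonate anion, so little free base remains to attack the γ-hydrogens. A full equivalent of benzyloxide then allows equilibrium formation of the methyl-side ketone enolate, which attacks one benzyl ester carbonyl in a Claisen condensation of the Dieckmann kind (ring bond C5–C6) with loss of benzyloxide. This closure is a 6-(enolendo)-exo-trig cyclisation, whereas the enolate on the internal CH2 could only close a four-membered ring and returns by proton exchange. The sequence is pulled forward by deprotonation of the product, a vinylogous acid, to its delocalised sodium enolate, which is the form held until the acetic acid quench. The closest known reaction type is the classical malonate–enone Michael–Claisen annulation that gives 5-substituted dihydroresorcinol carboxylates. The two new ring stereocentres (C1 and C2) arise without any controlling element, C1 being epimerisable in any case, and none is needed because both become sp2 in step 8. The selectivity that matters is chemoselectivity: conjugate addition must precede γ-deprotonation of 10 and vinylogous E1cB loss of the δ-silyloxy group, which is secured by the high acidity of the malonate, the low temperature of the first phase and the fact that in 12 the silyloxy group no longer stands in an eliminable relation to any carbanion. Matching the alkoxide to the ester makes transesterification invisible, and the two carbinol stereocentres, which are not adjacent to any acidic position, are untouched.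

Step 8
Reactants: 13 benzyl 6-[(2S,12S)-2,12-bis(tert-butyldimethylsilyloxy)tridecyl]-2,4-dioxocyclohexane-1-carboxylate
Product: 14 benzyl 2-[(2S,12S)-2,12-bis(tert-butyldimethylsilyloxy)tridecyl]-4,6-dihydroxybenzoate
Conditions: DDQ (1.15 equiv), anhydrous 1,4-dioxane, 80 °C
Reagents that add atoms: none
Why: Quinone dehydrogenation of a cyclic 1,3-dicarbonyl: hydride abstraction from C2–H of the C1=C6 enol (allylic, cation stabilised by the enol oxygen) and proton loss from C3 give a dienone that tautomerises to the resorcylate, erasing both ring stereocentres; the benzylic CH2 is meta to both phenols, so no quinone methide path to over-oxidation is open.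

Step 9
Reactants: 14 benzyl 2-[(2S,12S)-2,12-bis(tert-butyldimethylsilyloxy)tridecyl]-4,6-dihydroxybenzoate
Product: 15 benzyl 2,4-bis(acetyloxy)-6-[(2S,12S)-2,12-bis(acetyloxy)tridecyl]benzoate
Conditions: Ac2O (10 equiv), Bi(OTf)3 (5 mol%), MeCN, 0 °C → rt
Reagents that add atoms: acetic anhydride, CC(=O)OC(C)=O
Why: Metal triflate-catalysed acetolysis of silyl ethers: the activated anhydride acetylates the ether oxygen and silicon leaves as silyl acetate, so the C–O bonds at C2' and C12' are never broken (retention) and no free C2' hydroxyl appears beside the ester; the phenols are acetylated at the same time, which also deactivates the ring towards C-acylation.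

Step 10
Reactants: 15 benzyl 2,4-bis(acetyloxy)-6-[(2S,12S)-2,12-bis(acetyloxy)tridecyl]benzoate
Product: 16 benzyl 2-[(2S,12S)-2,12-bis(acetyloxy)tridecyl]-4,6-dihydroxybenzoate
Conditions: pyrrolidine (2.5 equiv), CH2Cl2, 0 °C; pH 4 buffer work-up
Reagents that add atoms: none
Why: Chemoselective aminolysis of aryl esters: aryl acetates are activated acyl donors with a phenoxide leaving group and react with a secondary amine at 0 °C, whereas the secondary alkyl acetates and the doubly ortho-substituted benzyl benzoate should be inert under these conditions.

Step 11
Reactants: 16 benzyl 2-[(2S,12S)-2,12-bis(acetyloxy)tridecyl]-4,6-dihydroxybenzoate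
Product: 17 2-[(2S,12S)-2,12-bis(acetyloxy)tridecyl]-4,6-dihydroxybenzoic acid
Conditions: H2 (1 atm), 10% Pd/C, EtOAc, rt
Reagents that add atoms: none
Why: Hydrogenolysis of the benzylic C–O bond of the ester over palladium under neutral conditions; acetates, phenols and the arene are untouched, and the acid is released at room temperature without acid or base, so neither decarboxylation nor lactone formation is provoked.

## Compound list

1 | 10-bromodec-1-ene | C=CCCCCCCCCBr | starting material
2 | (S)-propylene oxide, (2S)-2-methyloxirane | C[C@H]1CO1 | starting material
3 | dec-9-enylmagnesium bromide | C=CCCCCCCCC[Mg]Br | intermediate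
4 | (2S)-tridec-12-en-2-ol | C[C@H](O)CCCCCCCCCC=C | intermediate
5 | (2S)-11-(oxiran-2-yl)undecan-2-ol, epimer pair at the oxirane carbon | C[C@H](O)CCCCCCCCCC1CO1 | intermediate
6 | (2S)-11-[(2S)-oxiran-2-yl]undecan-2-ol | C[C@H](O)CCCCCCCCC[C@H]1CO1 | intermediate
7 | (4S,14S)-pentadec-1-ene-4,14-diol | C[C@H](O)CCCCCCCCC[C@H](O)CC=C | intermediate
8 | (4S,14S)-4,14-bis(tert-butyldimethylsilyloxy)pentadec-1-ene | CC(C)(C)[Si](C)(C)O[C@@H](CCCCCCCCC[C@H](C)O[Si](C)(C)C(C)(C)C)CC=C | intermediate
9 | but-3-en-2-one (methyl vinyl ketone) | CC(=O)C=C | starting material
10 | (3E,6S,16S)-6,16-bis(tert-butyldimethylsilyloxy)heptadec-3-en-2-one | CC(C)(C)[Si](C)(C)O[C@@H](CCCCCCCCC[C@H](C)O[Si](C)(C)C(C)(C)C)C/C=C/C(C)=O | intermediate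
11 | dibenzyl malonate | O=C(OCc1ccccc1)CC(=O)OCc1ccccc1 | starting material
12 | dibenzyl 2-[(6S,16S)-6,16-bis(tert-butyldimethylsilyloxy)-2-oxoheptadecan-4-yl]propanedioate (C4 unassigned) | CC(C)(C)[Si](C)(C)O[C@@H](CCCCCCCCC[C@H](C)O[Si](C)(C)C(C)(C)C)CC(CC(C)=O)C(C(=O)OCc1ccccc1)C(=O)OCc1ccccc1 | intermediate
13 | benzyl 6-[(2S,12S)-2,12-bis(tert-butyldimethylsilyloxy)tridecyl]-2,4-dioxocyclohexane-1-carboxylate (ring centres unassigned) | CC(C)(C)[Si](C)(C)O[C@@H](CCCCCCCCC[C@H](C)O[Si](C)(C)C(C)(C)C)CC1CC(=O)CC(=O)C1C(=O)OCc1ccccc1 | intermediate
14 | benzyl 2-[(2S,12S)-2,12-bis(tert-butyldimethylsilyloxy)tridecyl]-4,6-dihydroxybenzoate | CC(C)(C)[Si](C)(C)O[C@@H](CCCCCCCCC[C@H](C)O[Si](C)(C)C(C)(C)C)Cc1cc(O)cc(O)c1C(=O)OCc1ccccc1 | intermediate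
15 | benzyl 2,4-bis(acetyloxy)-6-[(2S,12S)-2,12-bis(acetyloxy)tridecyl]benzoate | CC(=O)O[C@@H](CCCCCCCCC[C@H](C)OC(C)=O)Cc1cc(OC(C)=O)cc(OC(C)=O)c1C(=O)OCc1ccccc1 | intermediate
16 | benzyl 2-[(2S,12S)-2,12-bis(acetyloxy)tridecyl]-4,6-dihydroxybenzoate | CC(=O)O[C@@H](CCCCCCCCC[C@H](C)OC(C)=O)Cc1cc(O)cc(O)c1C(=O)OCc1ccccc1 | intermediate
17 | 2-[(2S,12S)-2,12-bis(acetyloxy)tridecyl]-4,6-dihydroxybenzoic acid | CC(=O)O[C@@H](CCCCCCCCC[C@H](C)OC(C)=O)Cc1cc(O)cc(O)c1C(=O)O | target

## Step count and risk

Total step count: 11. Longest linear sequence: 11 steps (1 to 17); the route is linear, with 2, 9 and 11 entering as purchased partners.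

Least certain steps, with fallbacks:

Step 7 (key step). The most likely failure is γ-deprotonation of 10 followed by vinylogous β-elimination of silanolate, either before the conjugate addition or after reversal of the Michael addition during the hot second phase; this would cause irreversible loss of the C2' oxygen. The fallback exchanges the roles of the partners so that the electrophile is an enoate, whose γ-hydrogens are far less acidic. Setting out from 8, cross-metathesis with benzyl acrylate under the conditions of step 6 would give benzyl (2E,5S,15S)-5,15-bis(tert-butyldimethylsilyloxy)hexadec-2-enoate F1. Michael addition of benzyl acetoacetate to F1 and Claisen closure of the acetyl methyl group onto the chain-side benzyl ester (NaOCH2Ph, THF, then AcOH) would then form ring bonds C1–C2 and C4–C5, and the sequence comes back to the route at 13.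

Step 8. The most likely failure is incomplete dehydrogenation, because hydride abstraction from a strongly enolised, hydrogen-bonded β-keto ester can be slow, together with consumption of oxidant by the electron-rich product. The fallback is halogenation and dehydrohalogenation. Setting out from 13, its sodium enolate (NaHCO3 or the unquenched salt of step 7) would be brominated with N-bromosuccinimide in THF at 0 °C at the carbon between the two ring carbonyls, giving benzyl 3-bromo-6-[(2S,12S)-2,12-bis(tert-butyldimethylsilyloxy)tridecyl]-2,4-dioxocyclohexane-1-carboxylate F2. Warming F2 with Li2CO3 and LiBr in DMF should cause 1,4-elimination of hydrogen bromide from the dienol tautomer under buffered conditions that spare the silyl ethers, and the sequence comes back to the route at 14. Bromination at the ester-bearing ring carbon instead would converge on the same arene by 1,2-elimination.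

Step 9. The most likely failure is Lewis-acid activation of the benzyl ester so that the C2' oxygen closes the six-membered lactone with loss of the benzyl group, or incomplete exchange at the two hindered secondary silyl ethers. The fallback separates the operations. Setting out from 14, the phenols would be acetylated first (Ac2O, pyridine) to give benzyl 2,4-bis(acetyloxy)-6-[(2S,12S)-2,12-bis(tert-butyldimethylsilyloxy)tridecyl]benzoate F3, in which the ester is flanked by two ortho substituents, no longer hydrogen-bonded and therefore hindered. Desilylation with pyridine-buffered HF·pyridine in THF at 0 °C would give benzyl 2,4-bis(acetyloxy)-6-[(2S,12S)-2,12-dihydroxytridecyl]benzoate F4, whose C2' hydroxyl is free only briefly and under weakly acidic, cold conditions. F4 would be acetylated at once without purification (Ac2O, pyridine, DMAP), and the sequence comes back to the route at 15.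

Step 10. The most likely failure is slow cleavage of the hindered acetate ortho to the ester, with onset of aminolysis of the side-chain acetates on prolonged exposure, so that partially acetylated mixtures result. The fallback avoids phenolic acetates altogether. Setting out from 14, both phenols would be benzylated (BnBr, K2CO3, DMF) to give benzyl 2,4-bis(benzyloxy)-6-[(2S,12S)-2,12-bis(tert-butyldimethylsilyloxy)tridecyl]benzoate F5. The silyl-to-acetyl exchange of step 9 would give benzyl 2,4-bis(benzyloxy)-6-[(2S,12S)-2,12-bis(acetyloxy)tridecyl]benzoate F6. One hydrogenolysis (H2, Pd/C, EtOAc) would then remove all three benzyl groups, and the sequence comes back to the route at 17.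

Step 3. The most likely failure is incomplete hydrolysis of the (R)-oxirane epimer, through poor mixing of water with the waxy lipophilic substrate or reduction of the catalyst to inactive divalent cobalt, which would leave a C2' epimer that cannot be removed later. The fallback sets C2' by reagent-controlled allylation of an aldehyde. Setting out from 4, silylation (TBSCl, imidazole) would give tert-butyldimethyl{[(2S)-tridec-12-en-2-yl]oxy}silane F7, and ozonolysis (O3, CH2Cl2, −78 °C; PPh3) would give (11S)-11-(tert-butyldimethylsilyloxy)dodecanal F8. Brown allylboration would use the B-allyldiisopinocampheylborane made from (−)-α-pinene by way of (+)-B-methoxydiisopinocampheylborane and allylmagnesium bromide (Et2O, −78 °C; NaOH, H2O2). This reagent delivers allyl to the Re face of an aliphatic aldehyde and would give (4S,14S)-14-(tert-butyldimethylsilyloxy)pentadec-1-en-4-ol F9. Silylation of F9 comes back to the route at 8.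

## Further compounds

F1 | step 7 | benzyl (2E,5S,15S)-5,15-bis(tert-butyldimethylsilyloxy)hexadec-2-enoate | CC(C)(C)[Si](C)(C)O[C@@H](CCCCCCCCC[C@H](C)O[Si](C)(C)C(C)(C)C)C/C=C/C(=O)OCc1ccccc1
F2 | step 8 | benzyl 3-bromo-6-[(2S,12S)-2,12-bis(tert-butyldimethylsilyloxy)tridecyl]-2,4-dioxocyclohexane-1-carboxylate | CC(C)(C)[Si](C)(C)O[C@@H](CCCCCCCCC[C@H](C)O[Si](C)(C)C(C)(C)C)CC1CC(=O)C(Br)C(=O)C1C(=O)OCc1ccccc1
F3 | step 9 | benzyl 2,4-bis(acetyloxy)-6-[(2S,12S)-2,12-bis(tert-butyldimethylsilyloxy)tridecyl]benzoate | CC(C)(C)[Si](C)(C)O[C@@H](CCCCCCCCC[C@H](C)O[Si](C)(C)C(C)(C)C)Cc1cc(OC(C)=O)cc(OC(C)=O)c1C(=O)OCc1ccccc1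
F4 | step 9 | benzyl 2,4-bis(acetyloxy)-6-[(2S,12S)-2,12-dihydroxytridecyl]benzoate | O[C@@H](CCCCCCCCC[C@H](C)O)Cc1cc(OC(C)=O)cc(OC(C)=O)c1C(=O)OCc1ccccc1
F5 | step 10 | benzyl 2,4-bis(benzyloxy)-6-[(2S,12S)-2,12-bis(tert-butyldimethylsilyloxy)tridecyl]benzoate | CC(C)(C)[Si](C)(C)O[C@@H](CCCCCCCCC[C@H](C)O[Si](C)(C)C(C)(C)C)Cc1cc(OCc2ccccc2)cc(OCc2ccccc2)c1C(=O)OCc1ccccc1
F6 | step 10 | benzyl 2,4-bis(benzyloxy)-6-[(2S,12S)-2,12-bis(acetyloxy)tridecyl]benzoate | CC(=O)O[C@@H](CCCCCCCCC[C@H](C)OC(C)=O)Cc1cc(OCc2ccccc2)cc(OCc2ccccc2)c1C(=O)OCc1ccccc1
F7 | step 3 | tert-butyldimethyl{[(2S)-tridec-12-en-2-yl]oxy}silane | C=CCCCCCCCCC[C@H](C)O[Si](C)(C)C(C)(C)C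
F8 | step 3 | (11S)-11-(tert-butyldimethylsilyloxy)dodecanal | O=CCCCCCCCCC[C@H](C)O[Si](C)(C)C(C)(C)C
F9 | step 3 | (4S,14S)-14-(tert-butyldimethylsilyloxy)pentadec-1-en-4-ol | C=CC[C@@H](O)CCCCCCCCC[C@H](C)O[Si](C)(C)C(C)(C)C
A1 | alternative 1 | (3S)-3-[(10S)-10-(tert-butyldimethylsilyloxy)undecyl]-6,8-dimethoxyisochroman-1-one | O=C1O[C@@H](CCCCCCCCC[C@H](C)O[Si](C)(C)C(C)(C)C)Cc2cc(OC)cc(OC)c12
A2 | alternative 1 | (2S,12S)-12-(tert-butyldimethylsilyloxy)-1-chlorotridecan-2-ol | O[C@@H](CCCCCCCCC[C@H](C)O[Si](C)(C)C(C)(C)C)CCl
A3 | alternative 1 | 3,5-dimethoxybenzyne (1,2-didehydro-3,5-dimethoxybenzene) | COC1=CC(OC)=CC#C1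
A4 | alternative 2 | (2S,12S)-1-[3,5-bis(benzyloxy)phenyl]tridecane-2,12-diyl diacetate | CC(=O)O[C@@H](CCCCCCCCC[C@H](C)OC(C)=O)Cc1cc(OCc2ccccc2)cc(OCc2ccccc2)c1
A5 | alternative 2 | (3S,13S)-3-{[3,5-bis(benzyloxy)phenyl]methyl}-13-methylpentadecane-2,14-dione | CC(=O)[C@@H](CCCCCCCCC[C@H](C)C(C)=O)Cc1cc(OCc2ccccc2)cc(OCc2ccccc2)c1
A6 | alternative 3 | benzyl 2-[(2S,12S)-2,12-diacetoxytridecyl]-4,6-dihydroxybenzoate (identical with 16) | CC(=O)O[C@@H](CCCCCCCCC[C@H](C)OC(C)=O)Cc1cc(O)cc(O)c1C(=O)OCc1ccccc1
A7 | alternative 3 | benzyl (5S,15S)-5,15-bis(acetyloxy)hexadec-2-ynoate | CC(=O)O[C@@H](CCCCCCCCC[C@H](C)OC(C)=O)CC#CC(=O)OCc1ccccc1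
A8 | alternative 3 | 5,5-dimethyl-1,3-bis(trimethylsilyloxy)cyclohexa-1,3-diene | C[Si](C)(C)OC1=CC(O[Si](C)(C)C)=CC(C)(C)C1
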